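**Plan**
- Retrosynthetic cuts, in order: (i) the C4–C4a bond of the chroman, which turns the target into its achiral isomer, alkenylquinone 13; (ii) the quinone back to a p-methoxyphenol; (iii) the aryl–C(=CH2) bond (Negishi); (iv) the ArO–CH2 ether bond.
- Forward: the penta-oxygenated ring is made from 1,2,3,4-tetramethoxybenzene and MOM-protected (steps 1–2); 2,3,4-trimethoxyphenol is O-alkylated with 2,3-dibromopropene (step 3); the two are joined (step 4); the phenol is freed and oxidised to the quinone (steps 5–6); the pyran ring is closed last (step 7).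
- Enabling feature: the benzoquinone ring on C3. Its carbonyl remote from the side chain (C-4 of the dione) is conjugated through the quinone C5=C6 bond with an exocyclic C3=C4 methylene, so chroman C4 is a 1,6-acceptor for arene carbon C4a (ortho to O1, para to the 7-OMe), and C3 is the carbon protonated when the quinone is restored. The quinone is the activating group at its final oxidation level, so no helper has to be removed.
- Stereochemistry: C3, the only stereocentre, is set in step 7 by catalyst-controlled proton transfer; every earlier compound is achiral.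

Key step: step 7

Assumption: the sense of induction of the chiral acid in step 7 cannot be predicted from precedent, so the catalyst enantiomer is chosen once a first run shows the sense; 1 and 6 are taken as catalogue compounds.

**Step 1**
Reactants: 1 1,2,3,4-tetramethoxybenzene
Product: 4 2,3,4,5-tetramethoxyphenol, via 2,3,4,5-tetramethoxyphenyllithium 2 (not isolated), via lithium trimethoxy(2,3,4,5-tetramethoxyphenyl)borate 3 (not isolated)
Conditions: n-BuLi, TMEDA, THF, 0 °C; B(OMe)3, −78 °C → rt; then AcOH, 30% aq. H2O2, 0 °C → rt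
Reagents that add atoms: hydrogen peroxide, OO (phenol O of 4); for the intermediates only: n-butyllithium, [Li]CCCC (Li of 2 and 3); trimethyl borate, COB(OC)OC (B(OMe)3 unit of 3)
Why: Directed ortho-metalation next to a methoxy group (the two ring hydrogens are equivalent), borate trapping and C–B to C–O oxidation should give the phenol at the lithiated position (lithiation–borylation–oxidation).

**Step 2**
Reactants: 4 2,3,4,5-tetramethoxyphenol
Product: 5 1-(methoxymethoxy)-2,3,4,5-tetramethoxybenzene
Conditions: NaH, THF/DMF, 0 °C; MOMCl, 0 °C → rt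
Reagents that add atoms: chloromethyl methyl ether, COCCl
Why: Williamson O-alkylation of the sodium phenoxide should install the MOM group, which protects the phenol and directs the metalation in step 4.

**Step 3**
Reactants: 6 2,3,4-trimethoxyphenol; 7 2,3-dibromoprop-1-ene
Product: 8 1-[(2-bromoprop-2-en-1-yl)oxy]-2,3,4-trimethoxybenzene
Conditions: K2CO3, acetone, 50 °C
Reagents that add atoms: none
Why: Williamson ether synthesis by SN2 at the allylic CH2Br should be selective because the vinylic bromide is inert to phenoxide.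

**Step 4**
Reactants: 5 1-(methoxymethoxy)-2,3,4,5-tetramethoxybenzene; 8 1-[(2-bromoprop-2-en-1-yl)oxy]-2,3,4-trimethoxybenzene
Product: 11 1-(methoxymethoxy)-2,3,4,5-tetramethoxy-6-[3-(2,3,4-trimethoxyphenoxy)prop-1-en-2-yl]benzene, via [2-(methoxymethoxy)-3,4,5,6-tetramethoxyphenyl]lithium 9 (not isolated), via chloro[2-(methoxymethoxy)-3,4,5,6-tetramethoxyphenyl]zinc 10 (not isolated)
Conditions: n-BuLi, THF, 0 °C; ZnCl2, 0 °C → rt; then 8, Pd2(dba)3 (2 mol %), SPhos (8 mol %), THF, 60 °C
Reagents that add atoms: n-butyllithium, [Li]CCCC (Li of intermediate 9 only); zinc chloride, Cl[Zn]Cl (Zn and Cl of intermediate 10 only)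
Why: The only ring hydrogen of 5 lies between OMOM and OMe, so directed ortho-metalation is unambiguous, and the derived arylzinc should couple with the alkenyl bromide in a Negishi cross-coupling under a bulky biarylphosphine ligand that tolerates two ortho substituents.

**Step 5**
Reactants: 11 1-(methoxymethoxy)-2,3,4,5-tetramethoxy-6-[3-(2,3,4-trimethoxyphenoxy)prop-1-en-2-yl]benzene
Product: 12 2,3,4,5-tetramethoxy-6-[3-(2,3,4-trimethoxyphenoxy)prop-1-en-2-yl]phenol
Conditions: HCl (cat., from AcCl), MeOH, 0 °C → rt
Reagents that add atoms: none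
Why: Acid-catalysed acetal methanolysis should cleave the aryl MOM ether under conditions mild enough to spare the alkene, which is twisted out of conjugation by its two ortho neighbours and therefore slow to protonate.

**Step 6**
Reactants: 12 2,3,4,5-tetramethoxy-6-[3-(2,3,4-trimethoxyphenoxy)prop-1-en-2-yl]phenol
Product: 13 2,3,5-trimethoxy-6-[3-(2,3,4-trimethoxyphenoxy)prop-1-en-2-yl]cyclohexa-2,5-diene-1,4-dione
Conditions: PhI(OAc)2, MeCN/H2O (2:1), 0 °C; used at once in step 7
Reagents that add atoms: water, O
Why: Hypervalent-iodine oxidative demethylation of a p-methoxyphenol (ligand exchange at iodine needs the free OH, water adds at the para carbon, methanol leaves) should give the p-quinone only on the phenol ring and leave the aryl ether ring untouched.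

**Step 7**
Reactants: 13 2,3,5-trimethoxy-6-[3-(2,3,4-trimethoxyphenoxy)prop-1-en-2-yl]cyclohexa-2,5-diene-1,4-dione
Product: 15 2,3,5-trimethoxy-6-[(3S)-6,7,8-trimethoxy-3,4-dihydro-2H-chromen-3-yl]cyclohexa-2,5-diene-1,4-dione, via dienol 4-hydroxy-2,3,5-trimethoxy-6-(6,7,8-trimethoxy-2H-chromen-3(4H)-ylidene)cyclohexa-2,4-dien-1-one 14 (not isolated)
Conditions: 3,3′-bis(2,4,6-triisopropylphenyl)-BINOL N-triflylphosphoramide (10 mol %, enantiomer giving 3S), toluene, 0.02 M, −20 °C → 0 °C
Reagents that add atoms: none
Why: Proposed new method: the chiral acid hydrogen-bonds to the quinone C4=O, which is conjugated through C5=C6 with the exocyclic C=CH2, so the terminal CH2 becomes a 1,6-acceptor and is attacked by C6 of the trimethoxyphenoxy ring; loss of the arenium proton to the catalyst anion gives dienol 14, and the catalyst then delivers a proton to the exocyclic carbon while taking the enol O–H, which restores the quinone. The closest known reaction type is the tandem Friedel–Crafts conjugate addition/enantioselective protonation of 2-substituted acrylates and 2-vinyl azaarenes under chiral Brønsted or Lewis-acid-assisted Brønsted acid catalysis; the vinylogous relay through a quinone ring and the use of an alkoxyarene nucleophile are the untested parts. The pyran ring closes in the 6-endo-trig mode, the 5-exo alternative at the internal alkene carbon being mismatched because that carbon is the α-position of the acceptor and a cation there is destabilised by the quinone. The single stereocentre C3 is set by proton transfer to the Re face of the exocyclic carbon of 14 (priorities OCH2 > quinonoid C > ArCH2), controlled by the chiral pocket of the catalyst, as the substrate has no other stereo-element. The step needs terminal-carbon regioselectivity (secured by the polarisation above and by the fully substituted quinone ring, which leaves no ring position open to direct arylation), ortho-site selectivity on the arene (only one ortho position is free, and it is activated by the ether oxygen and the para methoxy group) and a protonation that outruns acid-mediated re-enolisation of the product (low temperature, no base, non-polar solvent).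

**Compound list**
1 | 1,2,3,4-tetramethoxybenzene | COc1ccc(OC)c(OC)c1OC | starting material
2 | 2,3,4,5-tetramethoxyphenyllithium | [Li]c1cc(OC)c(OC)c(OC)c1OC | intermediate
3 | lithium trimethoxy(2,3,4,5-tetramethoxyphenyl)borate | [Li+].CO[B-](OC)(OC)c1cc(OC)c(OC)c(OC)c1OC | intermediate
4 | 2,3,4,5-tetramethoxyphenol | Oc1cc(OC)c(OC)c(OC)c1OC | intermediate
5 | 1-(methoxymethoxy)-2,3,4,5-tetramethoxybenzene | COCOc1cc(OC)c(OC)c(OC)c1OC | intermediate
6 | 2,3,4-trimethoxyphenol | COc1ccc(O)c(OC)c1OC | starting material
7 | 2,3-dibromoprop-1-ene | BrCC(Br)=C | starting material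
8 | 1-[(2-bromoprop-2-en-1-yl)oxy]-2,3,4-trimethoxybenzene | C=C(Br)COc1ccc(OC)c(OC)c1OC | intermediate
9 | [2-(methoxymethoxy)-3,4,5,6-tetramethoxyphenyl]lithium | [Li]c1c(OCOC)c(OC)c(OC)c(OC)c1OC | intermediate
10 | chloro[2-(methoxymethoxy)-3,4,5,6-tetramethoxyphenyl]zinc | Cl[Zn]c1c(OCOC)c(OC)c(OC)c(OC)c1OC | intermediate
11 | 1-(methoxymethoxy)-2,3,4,5-tetramethoxy-6-[3-(2,3,4-trimethoxyphenoxy)prop-1-en-2-yl]benzene | C=C(COc1ccc(OC)c(OC)c1OC)c1c(OCOC)c(OC)c(OC)c(OC)c1OC | intermediate
12 | 2,3,4,5-tetramethoxy-6-[3-(2,3,4-trimethoxyphenoxy)prop-1-en-2-yl]phenol | C=C(COc1ccc(OC)c(OC)c1OC)c1c(O)c(OC)c(OC)c(OC)c1OC | intermediate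
13 | 2,3,5-trimethoxy-6-[3-(2,3,4-trimethoxyphenoxy)prop-1-en-2-yl]cyclohexa-2,5-diene-1,4-dione | COC1=C(OC)C(=O)C(C(=C)COc2ccc(OC)c(OC)c2OC)=C(OC)C1=O | intermediate
14 | 4-hydroxy-2,3,5-trimethoxy-6-(6,7,8-trimethoxy-2H-chromen-3(4H)-ylidene)cyclohexa-2,4-dien-1-one (dienol, alkene geometry not defined) | COC1=C(OC)C(=O)C(=C2COc3c(cc(OC)c(OC)c3OC)C2)C(OC)=C1O | intermediate
15 | 2,3,5-trimethoxy-6-[(3S)-6,7,8-trimethoxy-3,4-dihydro-2H-chromen-3-yl]cyclohexa-2,5-diene-1,4-dione | COC1=C(OC)C(=O)C([C@H]2COc3c(cc(OC)c(OC)c3OC)C2)=C(OC)C1=O | target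

**Step count and risks**
Total: 7 steps. Longest linear sequence: 6 steps (1, 2, 4, 5, 6, 7).

Step 7 (Proposed new method). The acid may fail to activate the twisted, donor-substituted alkenylquinone enough for the arene to add. The proton transfer to C3 may show poor facial discrimination, and reversible enolisation of the product may erode the enantiomeric purity. A charge-accelerated [3,3] shift of the allyl aryl ether followed by phenol addition would reach the same dienol 14 and is therefore not destructive. Fallback by known chemistry, leaving the route at 11 and returning at 15: aromatic Claisen rearrangement (N,N-diethylaniline, 190 °C) should move the allyl unit to the only free ortho position and give 2,3,4-trimethoxy-6-{2-[2-(methoxymethoxy)-3,4,5,6-tetramethoxyphenyl]prop-2-en-1-yl}phenol F1. Catalyst-controlled asymmetric hydroboration of the 1,1-disubstituted aryl alkene (chiral Co or NHC–Cu catalyst, excess HBpin to cover the phenol O–H, then NaBO3) should give 2,3,4-trimethoxy-6-{(2S)-3-hydroxy-2-[2-(methoxymethoxy)-3,4,5,6-tetramethoxyphenyl]propyl}phenol F2. Mitsunobu etherification (PPh3, DIAD, THF) should close the pyran ring without touching the stereocentre and give (3S)-6,7,8-trimethoxy-3-[2-(methoxymethoxy)-3,4,5,6-tetramethoxyphenyl]-3,4-dihydro-2H-chromene F3. HCl/MeOH should free 2,3,4,5-tetramethoxy-6-[(3S)-6,7,8-trimethoxy-3,4-dihydro-2H-chromen-3-yl]phenol F4, and PhI(OAc)2 in MeCN/H2O should oxidise F4 to 15.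

Step 4. Transmetalation and reductive elimination at the doubly ortho-substituted arylzinc may be slow, and the alkenyl-palladium intermediate may lose aryloxide by β-elimination or Pd(0) may ionise the allylic aryl ether. Fallback, leaving the route at 5 and 6 and returning at 11: alkylation of 6 with 2-chloro-N-methoxy-N-methylacetamide (K2CO3, DMF) should give N-methoxy-N-methyl-2-(2,3,4-trimethoxyphenoxy)acetamide F5. Acylation of aryllithium 9 (from 5, n-BuLi) with F5 (THF, −78 °C) should give 1-[2-(methoxymethoxy)-3,4,5,6-tetramethoxyphenyl]-2-(2,3,4-trimethoxyphenoxy)ethan-1-one F6. Wittig methylenation of F6 (Ph3PCH3Br, KOtBu, toluene, 80 °C) should give 11.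

Step 6. The phenoxenium-type intermediate may be captured by the ortho alkenyl group or the electron-rich aryl ether instead of water, water may add ortho instead of para, and the alkenylquinone may be lost by oligomerisation during isolation. Fallback, leaving the route at 4 and 8 and returning at 13, with the oxidation done before the alkene and the second ring are present: NBS (MeCN, 0 °C) should brominate the only free ring position of 4 and give 2-bromo-3,4,5,6-tetramethoxyphenol F7. PhI(OAc)2 in MeCN/H2O should give 2-bromo-3,5,6-trimethoxycyclohexa-2,5-diene-1,4-dione F8. Miyaura borylation of 8 (B2pin2, PdCl2(dppf), KOAc, dioxane) should give 4,4,5,5-tetramethyl-2-[3-(2,3,4-trimethoxyphenoxy)prop-1-en-2-yl]-1,3,2-dioxaborolane F9. Suzuki–Miyaura coupling of F8 with F9 (Pd(PPh3)4, K3PO4, dioxane/H2O, 60 °C) should give 13.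

**Further compounds**
F1 | step 7 | 2,3,4-trimethoxy-6-{2-[2-(methoxymethoxy)-3,4,5,6-tetramethoxyphenyl]prop-2-en-1-yl}phenol | C=C(Cc1cc(OC)c(OC)c(OC)c1O)c1c(OCOC)c(OC)c(OC)c(OC)c1OC
F2 | step 7 | 2,3,4-trimethoxy-6-{(2S)-3-hydroxy-2-[2-(methoxymethoxy)-3,4,5,6-tetramethoxyphenyl]propyl}phenol | OC[C@@H](Cc1cc(OC)c(OC)c(OC)c1O)c1c(OCOC)c(OC)c(OC)c(OC)c1OC
F3 | step 7 | (3S)-6,7,8-trimethoxy-3-[2-(methoxymethoxy)-3,4,5,6-tetramethoxyphenyl]-3,4-dihydro-2H-chromene | COCOc1c([C@H]2COc3c(cc(OC)c(OC)c3OC)C2)c(OC)c(OC)c(OC)c1OC
F4 | step 7 | 2,3,4,5-tetramethoxy-6-[(3S)-6,7,8-trimethoxy-3,4-dihydro-2H-chromen-3-yl]phenol | Oc1c([C@H]2COc3c(cc(OC)c(OC)c3OC)C2)c(OC)c(OC)c(OC)c1OC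
F5 | step 4 | N-methoxy-N-methyl-2-(2,3,4-trimethoxyphenoxy)acetamide | CON(C)C(=O)COc1ccc(OC)c(OC)c1OC
F6 | step 4 | 1-[2-(methoxymethoxy)-3,4,5,6-tetramethoxyphenyl]-2-(2,3,4-trimethoxyphenoxy)ethan-1-one | O=C(COc1ccc(OC)c(OC)c1OC)c1c(OCOC)c(OC)c(OC)c(OC)c1OC
F7 | step 6 | 2-bromo-3,4,5,6-tetramethoxyphenol | Oc1c(Br)c(OC)c(OC)c(OC)c1OC
F8 | step 6 | 2-bromo-3,5,6-trimethoxycyclohexa-2,5-diene-1,4-dione | COC1=C(OC)C(=O)C(Br)=C(OC)C1=O
F9 | step 6 | 4,4,5,5-tetramethyl-2-[3-(2,3,4-trimethoxyphenoxy)prop-1-en-2-yl]-1,3,2-dioxaborolane | C=C(COc1ccc(OC)c(OC)c1OC)B1OC(C)(C)C(C)(C)O1
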